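The readings were computed with made-up constants, and the scatter is random.

1.90 of nucleophile and free base together is what the violet flask holds per electrophile, and my bench count asks for two per coupling: the nucleophile consumed, plus a taker for the acid I assume each coupling sets free, either free base or spare nucleophile.

all flasks: electrophile 0.20 M
- north-east: nucleophile 1.1 equiv; free base 0.49 equiv; run made earlier
- east: nucleophile 1.1 equiv; free base 1.2 equiv; run made earlier
- green: nucleophile 1.10 equiv; free base 1.60 equiv; time 15 min
- violet: nucleophile 1.10 equiv; free base 0.800 equiv; time 15 min

- north-east (time / min: electrophile / %, target / %): 2.00: 20, 80; 4.00: 15, 81; 5.00: 13, 83; 8.00: 16, 81; 10.0: 13, 80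
- east (time / min: electrophile / %, target / %): 0.833: 12, 89; 1.33: 9, 93; 2.50: 3, 99; 4.00: 1, 95; 6.00: 0, 100; 10.0: 0, 100

(standard deviation of a reading: 2 percentage points)

- the numbers in the tables scatter with a standard deviation of 2 percentage points
- a reading or a percentage of target counts all its forms, free or not

1. part of the electrophile that has reacted at the end, green
2. part of the electrophile that has reacted at the end, violet
3. what raising the equivalents of free base from its lowest to its highest value here does to the part of the electrophile that has reacted (changes below 5 percentage points count as none) (no change / it rises / it falls)

For violet this gives 95.0%: the stop, the smallest of full conversion, the nucleophile equivalents and half the summed equivalents. I test it on the north-east run, where the stop is 79.5%. Its last three electrophile readings put the reacted part at 86.0%, so the count reads 6.5 percentage points low there. In the east run the stop is 100%, and the electrophile reads 0% at 10.0 min.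

The border is the ratio of free base to nucleophile: above one, half the sum exceeds the nucleophile charge, and nucleophile becomes the limiting reagent unless it exceeds the electrophile. Violet stands at 0.727. Green stands at 1.45, over the border, but its 1.10 equiv of nucleophile still covers the electrophile, so its stop is 100%. The gap of 5 points sits on the margin of 5 points, and the north-east run read above its stop, so I commit to no change, narrowly.

The forecast gives 100% (98% to 100%) for green, 96% (92% to 99%) for violet, one point above my stop, and it rises, on the grounds that “each coupling releases one equivalent of acid”.

The flask gives >99.9% for green and 97.7% for violet, so the trend is no change, a change of 2.3 points. At 15.0 min violet still holds c(acid set free) = 0.00637 M, unbound, which is 3.19% of the electrophile charged, while the stop counts that acid as taken. Violet ends 2.7 points above its stop.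

    acid set free + free base ⇌ salt of the base, settled at all times (K = 1.10 × 10⁵ /M)
    acid set free + target → side product (k = 0.340 /M/s)
    electrophile + nucleophile → acid set free + target (k = 0.480 /M/s)
    nucleophile + acid set free ⇌ protonated nucleophile, settled at all times (K = 1700 /M)
    crystals ⇌ target, rate k5*(cs5 - [target]) while solid is left; crystals form when [target] > cs5 (solubility = 4.70 mM, k = 0.760 /s)

The neighbour of violet with 0.660 equiv of nucleophile has a ratio of 1.21, over the border, so its stop is 66.0%. That flask gives 66.0%, with 0% of its nucleophile and 18% of its free base left.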